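**Retrosynthetic overview**
- The acid comes from a masked acrolein (acetal → enal → acid), the C-9 ester from acylation with (3S)-3-methylpentanoic acid, and the axial 9α-alcohol from equatorial hydride delivery to a C-9 ketone.
- The axial 7α side chain comes from cuprate addition of an α-acrolein anion equivalent to a trans-fused Δ7-en-9-one.
- The enone comes from IBX oxidation/dehydrogenation of a diol made by α-face hydroboration of a tetrasubstituted Δ4 alkene, which sets C-4 and C-5 together.
- The alkene comes from methyl coupling of an enol triflate, itself formed by enantioselective copper-catalysed methyl addition to the C2h-symmetric 2,3,4,6,7,8-hexahydronaphthalene-1,5-dione (key step: sets C-10 and differentiates the two carbonyls).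
- The ene-dione comes from Birch reduction/hydrolysis of 5-methoxy-1-tetralone; both rings are inherited from the naphthalene skeleton, so no ring is formed, only the arene ring is dearomatised.

Assumption: 1, 11 and 14 are bought; eudesmane numbering is used in the text, and the target is (4R,5R,7R,9R,10S,3'S), i.e. H-5, 4-OH, the C-7 side chain and the C-9 ester all lie on the face opposite the C-10 methyl.

**Step 1**
Reactants: 1 5-methoxy-3,4-dihydronaphthalen-1(2H)-one
Product: 3 2,3,4,6,7,8-hexahydronaphthalene-1,5-dione, via methoxy diene ketone 2 (not isolated)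
Conditions: K (2.5 equiv), NH3(l)/THF, t-BuOH (1 equiv), −78 °C; NH4Cl; then 2 M HCl, THF, 45 °C
Reagents that add atoms: water, O
Why: Birch-type reduction of an aryl ketone (Narisada–Watanabe enolate formation) puts the ring proton para to the acyl-bearing carbon and ortho to OMe, where both groups direct it, and aqueous acid then hydrolyses the methyl enol ether and moves the remaining alkene into the tetrasubstituted position conjugated to both carbonyls; no stereocentre remains.

**Step 2**
Reactants: 3 2,3,4,6,7,8-hexahydronaphthalene-1,5-dione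
Product: 5 (4aS)-4a-methyl-5-oxo-2,3,4,4a,5,6,7,8-octahydronaphthalen-1-yl trifluoromethanesulfonate, via aluminum enolate 4 (not isolated)
Conditions: Me3Al (1.5 equiv), Cu(O2CC4H3S) (copper thiophene-2-carboxylate, 5 mol%), phosphoramidite L1 (10 mol%; 1,1'-binaphthyl-2,2'-diyl N,N-bis(1-phenylethyl)phosphoramidite, the diastereomer with like descriptors at the axis and both centres; enantiomer chosen for the configuration of 5), Et2O, −30 °C; then Tf2O (1.6 equiv), −78 → 0 °C
Reagents that add atoms: trimethylaluminum, C[Al](C)C; trifluoromethanesulfonic anhydride, O=S(=O)(OS(=O)(=O)C(F)(F)F)C(F)(F)F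
Why: Proposed new method: each carbon of the tetrasubstituted alkene in 3 is β to one carbonyl and α to the other (an ene-1,4-dione), so the acceptor should be electrophilic enough for copper–phosphoramidite methyl transfer from Me3Al (π-complex, trivalent copper intermediate, reductive elimination) despite full substitution; the two alkene carbons are related by the C2 axis, so the catalyst only has to choose one π-face, which sets the quaternary centre (4aS; whichever ligand enantiomer delivers it in a test run is used) and leaves a regiodefined aluminum enolate that is O-triflated; the closest known reactions are copper-catalysed asymmetric conjugate additions of Me3Al to 3-substituted cyclohexenones (quaternary centres, enolate trapping with hard electrophiles) and copper-catalysed desymmetrising additions to cyclopent-4-ene-1,3-diones.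

**Step 3**
Reactants: 5 (4aS)-4a-methyl-5-oxo-2,3,4,4a,5,6,7,8-octahydronaphthalen-1-yl trifluoromethanesulfonate
Product: 6 (8aS)-5,8a-dimethyl-3,4,6,7,8,8a-hexahydronaphthalen-1(2H)-one
Conditions: MeZnCl (2 equiv), Pd(PPh3)4 (5 mol%), THF, 55 °C
Reagents that add atoms: methylzinc chloride, C[Zn]Cl
Why: Negishi cross-coupling of an alkenyl triflate; MeZnCl does not touch the neopentyl ketone and the quaternary centre is unaffected.

**Step 4**
Reactants: 6 (8aS)-5,8a-dimethyl-3,4,6,7,8,8a-hexahydronaphthalen-1(2H)-one
Product: 8 (1R,4aS,8aR)-1,4a-dimethyldecahydronaphthalene-1,5-diol (both epimers at the secondary carbinol), via alkylborane 7 (not isolated)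
Conditions: BH3·THF (4 equiv), THF, 0 → 45 °C; then 3 M NaOH, 30% H2O2, 0 → 50 °C
Reagents that add atoms: borane, B (boron is present only in 7); hydrogen peroxide, OO
Why: Hydroboration–oxidation: BH3 adds syn across the tetrasubstituted alkene from the face opposite the angular methyl with boron on C-4 (the carbon remote from the quaternary centre), so oxidation with retention gives the 4α tertiary alcohol (4R) and the 5α hydrogen (5R, trans ring fusion) in one operation; the ketone is reduced on the way and that carbinol centre is erased in step 5.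

**Step 5**
Reactants: 8 (1R,4aS,8aR)-1,4a-dimethyldecahydronaphthalene-1,5-diol
Product: 10 (4aR,5R,8aS)-5-hydroxy-5,8a-dimethyl-4a,5,6,7,8,8a-hexahydronaphthalen-1(4H)-one, via hydroxy ketone 9 (not isolated)
Conditions: IBX (3.5 equiv), DMSO/fluorobenzene (1:2), 70 °C
Reagents that add atoms: none
Why: IBX alcohol oxidation followed by IBX α,β-dehydrogenation of the ketone (Nicolaou conditions); the quaternary C-10 leaves only C-8 enolisable, so a single enone forms, the tertiary alcohol is inert and no stereocentre changes.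

**Step 6**
Reactants: 10 (4aR,5R,8aS)-5-hydroxy-5,8a-dimethyl-4a,5,6,7,8,8a-hexahydronaphthalen-1(4H)-one; 11 2-bromo-3,3-diethoxyprop-1-ene
Product: 12 (3R,4aR,5R,8aS)-3-(3,3-diethoxyprop-1-en-2-yl)-5-hydroxy-5,8a-dimethyloctahydronaphthalen-1(2H)-one
Conditions: 11 (3.2 equiv), t-BuLi (6.4 equiv), Et2O, −78 °C; CuBr·SMe2 (1.6 equiv), −78 → −40 °C; then 10, THF, −78 → −30 °C; aq. NH4Cl/NH3
Reagents that add atoms: none
Why: Gilman cuprate conjugate addition of Boeckman's α-acrolein anion equivalent: on the trans-fused enone the nucleophile enters C-7 along the axial trajectory that leads to a chair enolate, i.e. from the α face opposite the angular methyl (as in cuprate additions to 5α-steroidal enones), giving the axial 7α side chain (7R); the excess reagent covers the free tertiary OH.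

**Step 7**
Reactants: 12 (3R,4aR,5R,8aS)-3-(3,3-diethoxyprop-1-en-2-yl)-5-hydroxy-5,8a-dimethyloctahydronaphthalen-1(2H)-one
Product: 13 (1R,4aS,5R,7R,8aR)-7-(3,3-diethoxyprop-1-en-2-yl)-1,4a-dimethyldecahydronaphthalene-1,5-diol
Conditions: LiBH(s-Bu)3 (2.5 equiv), THF, −78 °C; then aq. NaOH, H2O2, 0 °C
Reagents that add atoms: none
Why: Selectride reduction: the axial approach to C-9 is blocked by the syn-axial C-7 substituent, so the bulky hydride comes from the equatorial β side and gives the axial 9α alcohol (9R), cis to the side chain.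

**Step 8**
Reactants: 13 (1R,4aS,5R,7R,8aR)-7-(3,3-diethoxyprop-1-en-2-yl)-1,4a-dimethyldecahydronaphthalene-1,5-diol; 14 (3S)-3-methylpentanoic acid
Product: 15 (1R,3R,4aR,5R,8aS)-3-(3,3-diethoxyprop-1-en-2-yl)-5-hydroxy-5,8a-dimethyldecahydronaphthalen-1-yl (3S)-3-methylpentanoate
Conditions: 14 (2 equiv), 2,4,6-trichlorobenzoyl chloride (2 equiv), Et3N (4 equiv), THF, rt; then 13, DMAP (2 equiv), toluene, 70 °C
Reagents that add atoms: none
Why: Yamaguchi esterification through the mixed anhydride acylates the hindered secondary alcohol while the tertiary C-4 alcohol stays free; neither the carbinol centre nor the β-stereocentre of the acid can epimerise.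

**Step 9**
Reactants: 15 (1R,3R,4aR,5R,8aS)-3-(3,3-diethoxyprop-1-en-2-yl)-5-hydroxy-5,8a-dimethyldecahydronaphthalen-1-yl (3S)-3-methylpentanoate
Product: 17 2-[(2R,4R,4aS,8R,8aR)-8-hydroxy-4a,8-dimethyl-4-{[(3S)-3-methylpentanoyl]oxy}decahydronaphthalen-2-yl]prop-2-enoic acid (target), via enal 16 (not isolated)
Conditions: PPTS (0.2 equiv), acetone/H2O (9:1), 40 °C; then NaClO2, NaH2PO4, 2-methylbut-2-ene, t-BuOH/H2O, 0 °C → rt
Reagents that add atoms: water, O; sodium chlorite, [Na+].[O-]Cl=O
Why: Acid-catalysed acetal hydrolysis to the 2-substituted acrolein followed by Pinnick oxidation of the enal to the acrylic acid; the mild buffered conditions leave the ester, the tertiary alcohol and all stereocentres untouched.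

**Compound list**
1 | 5-methoxy-3,4-dihydronaphthalen-1(2H)-one (5-methoxy-1-tetralone) | COc1cccc2C(=O)CCCc12 | starting material
2 | 5-methoxy-3,4,6,8a-tetrahydronaphthalen-1(2H)-one (racemic) | COC1=C2CCCC(=O)C2C=CC1 | intermediate
3 | 2,3,4,6,7,8-hexahydronaphthalene-1,5-dione | O=C1CCCC2=C1CCCC2=O | intermediate
4 | dimethylaluminum (4aS)-4a-methyl-5-oxo-2,3,4,4a,5,6,7,8-octahydronaphthalen-1-olate | C[Al](C)OC1=C2CCCC(=O)[C@@]2(C)CCC1 | intermediate
5 | (4aS)-4a-methyl-5-oxo-2,3,4,4a,5,6,7,8-octahydronaphthalen-1-yl trifluoromethanesulfonate | FC(F)(F)S(=O)(=O)OC1=C2CCCC(=O)[C@@]2(C)CCC1 | intermediate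
6 | (8aS)-5,8a-dimethyl-3,4,6,7,8,8a-hexahydronaphthalen-1(2H)-one | CC1=C2CCCC(=O)[C@@]2(C)CCC1 | intermediate
7 | borane adduct of 6: BH2 on C-4 (α face), H-5 α, C-9 oxygen as O-BH2 | BOC1CCC[C@H]2[C@](C)(B)CCC[C@]12C | intermediate
8 | (1R,4aS,8aR)-1,4a-dimethyldecahydronaphthalene-1,5-diol (epimers at the secondary carbinol) | OC1CCC[C@H]2[C@](C)(O)CCC[C@]12C | intermediate
9 | (4aR,5R,8aS)-5-hydroxy-5,8a-dimethyloctahydronaphthalen-1(2H)-one | O=C1CCC[C@H]2[C@](C)(O)CCC[C@]12C | intermediate
10 | (4aR,5R,8aS)-5-hydroxy-5,8a-dimethyl-4a,5,6,7,8,8a-hexahydronaphthalen-1(4H)-one | O=C1C=CC[C@H]2[C@](C)(O)CCC[C@]12C | intermediate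
11 | 2-bromo-3,3-diethoxyprop-1-ene | C=C(Br)C(OCC)OCC | starting material
12 | (3R,4aR,5R,8aS)-3-(3,3-diethoxyprop-1-en-2-yl)-5-hydroxy-5,8a-dimethyloctahydronaphthalen-1(2H)-one | C=C(C(OCC)OCC)[C@@H]1C[C@@H]2[C@](C)(CCC[C@@]2(C)O)C(=O)C1 | intermediate
13 | (1R,4aS,5R,7R,8aR)-7-(3,3-diethoxyprop-1-en-2-yl)-1,4a-dimethyldecahydronaphthalene-1,5-diol | C=C(C(OCC)OCC)[C@@H]1C[C@@H]2[C@](C)(CCC[C@@]2(C)O)[C@H](O)C1 | intermediate
14 | (3S)-3-methylpentanoic acid | CC[C@H](C)CC(=O)O | starting material
15 | (1R,3R,4aR,5R,8aS)-3-(3,3-diethoxyprop-1-en-2-yl)-5-hydroxy-5,8a-dimethyldecahydronaphthalen-1-yl (3S)-3-methylpentanoate | C=C(C(OCC)OCC)[C@@H]1C[C@@H]2[C@](C)(CCC[C@@]2(C)O)[C@H](OC(=O)C[C@@H](C)CC)C1 | intermediate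
16 | (1R,3R,4aR,5R,8aS)-5-hydroxy-5,8a-dimethyl-3-(3-oxoprop-1-en-2-yl)decahydronaphthalen-1-yl (3S)-3-methylpentanoate | C=C(C=O)[C@@H]1C[C@@H]2[C@](C)(CCC[C@@]2(C)O)[C@H](OC(=O)C[C@@H](C)CC)C1 | intermediate
17 | 2-[(2R,4R,4aS,8R,8aR)-8-hydroxy-4a,8-dimethyl-4-{[(3S)-3-methylpentanoyl]oxy}decahydronaphthalen-2-yl]prop-2-enoic acid | C=C(C(=O)O)[C@@H]1C[C@@H]2[C@](C)(CCC[C@@]2(C)O)[C@H](OC(=O)C[C@@H](C)CC)C1 | target

**Step count and risks**
Total step count: 9. Longest linear sequence: 9 steps (1 → 17); 11 and 14 enter as bought reagents.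

The three operations most likely to fail:

- **The copper-catalysed methyl addition with triflation (step 2).** It is the least precedented operation, since a fully substituted alkene may react slowly or with low face selectivity. The fallback sets out from 3 and comes back at 5.
  - Both carbonyls of 3 are reduced with (R)-Me-CBS oxazaborolidine and BH3·SMe2 to the C2-symmetric (1S,5S)-1,2,3,4,5,6,7,8-octahydronaphthalene-1,5-diol F3.
  - The two allylic hydroxyls direct Et2Zn/CH2I2 cyclopropanation to their own face, giving (1R,2S,6R,7S)-tricyclo[4.4.1.0^1,6]undecane-2,7-diol F4.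
  - Dess–Martin oxidation gives (1R,6R)-tricyclo[4.4.1.0^1,6]undecane-2,7-dione F5.
  - Li (2.1 equiv) in NH3 cleaves the cyclopropane bond that overlaps with the carbonyl π system (either of the two homotopic CH2–C bonds). This turns the CH2 into the angular methyl and leaves the regiodefined lithium enolate, which PhNTf2 traps as 5.

- **The hydroboration of the hindered tetrasubstituted alkene (step 4).** It may be slow or may place boron on the ring-fusion carbon. The fallback sets out from 3 and comes back at 8.
  - The methyl addition of step 2 is quenched with aqueous NH4Cl instead of Tf2O, and the product is equilibrated with NaOMe/MeOH to the trans-fused (4aS,8aR)-4a-methyloctahydronaphthalene-1,5-dione F6.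
  - Ph3P=CH2 methylenates only the ketone that is not next to the quaternary carbon, giving (4aS,8aS)-8a-methyl-5-methylideneoctahydronaphthalen-1(2H)-one F7.
  - mCPBA epoxidises the exocyclic alkene from the face anti to the angular methyl, giving (1R,4aS,8aR)-4a-methyloctahydrospiro[naphthalene-1,2'-oxiran]-5-one F8.
  - LiAlH4 opens the oxirane at its CH2 and reduces the ketone, which gives diol 8.

- **The dissolving-metal reduction of the aryl ketone (step 1).** It can over-reduce the carbonyl or give mixtures of alkene isomers. The fallback sets out from 1 and comes back at 3.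
  - NaBH4 reduces 1 to 5-methoxy-1,2,3,4-tetrahydronaphthalen-1-ol F1.
  - A standard Birch reduction of the anisole ring (Li, NH3, EtOH; the benzylic alkoxide is not cleaved) followed by aqueous HCl gives the conjugated enone 5-hydroxy-3,4,5,6,7,8-hexahydronaphthalen-1(2H)-one F2.
  - MnO2 oxidises the allylic alcohol to 3.

**Further compounds**
F1 | step 1 | 5-methoxy-1,2,3,4-tetrahydronaphthalen-1-ol (racemic) | COc1cccc2C(O)CCCc12
F2 | step 1 | 5-hydroxy-3,4,5,6,7,8-hexahydronaphthalen-1(2H)-one (racemic) | O=C1CCCC2=C1CCCC2O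
F3 | step 2 | (1S,5S)-1,2,3,4,5,6,7,8-octahydronaphthalene-1,5-diol | O[C@H]1CCCC2=C1CCC[C@@H]2O
F4 | step 2 | (1R,2S,6R,7S)-tricyclo[4.4.1.0^1,6]undecane-2,7-diol | O[C@H]1CCC[C@@]23C[C@@]12CCC[C@@H]3O
F5 | step 2 | (1R,6R)-tricyclo[4.4.1.0^1,6]undecane-2,7-dione | O=C1CCC[C@@]23C[C@@]12CCCC3=O
F6 | step 4 | (4aS,8aR)-4a-methyloctahydronaphthalene-1,5-dione | O=C1CCC[C@H]2C(=O)CCC[C@]12C
F7 | step 4 | (4aS,8aS)-8a-methyl-5-methylideneoctahydronaphthalen-1(2H)-one | O=C1CCC[C@H]2C(=C)CCC[C@]12C
F8 | step 4 | (1R,4aS,8aR)-4a-methyloctahydrospiro[naphthalene-1,2'-oxiran]-5-one (oxirane O anti to the angular methyl) | O=C1CCC[C@H]2[C@@]3(CO3)CCC[C@]12C
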